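**Retrosynthetic overview**

1. The target is the all-trans (1R,2S,3S) 1-aryl-tetralin-2,3-dimethanol. The strategic cut is the C1–aryl bond, giving aryllithium 15 and the flat naphthalene 12, in which ring B is at the aromatic oxidation level, the C2 CH2OH is raised to a chiral oxazoline and the C3 CH2OH is a silyl ether.
2. Enabling feature: C1 is the benzylic carbon of ring B between C8a of ring A and C2, and C2 carries a one-carbon substituent. With ring B aromatic and that substituent an oxazoline, C1 becomes the β-carbon of a vinylogous imidate, and attack there costs only the aromaticity of ring B while ring A stays benzenoid.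
3. Ring order: ring A is bought (vanillin benzyl ether). Ring B is annulated onto it by a Heck–aldol benzannulation (bonds C8a–C1 and C3–C4) that differentiates the C2 and C3 carboxyl groups, and is then dearomatized by the key step.
4. After the key step: oxazoline to CH2OH, hydroxyl-directed hydrogenation of C3=C4 to set C3, then global deprotection.

Key step: step 8

Assumption: the facial sense of the oxazoline-directed addition is taken from the accepted model (aryllithium bound to nitrogen, aryl delivered anti to the C4 tert-butyl group), which calls for the (R) auxiliary; all bicyclic intermediates are numbered as the target tetralin (C1 aryl-bearing, C2 and C3 hydroxymethyl-bearing, C6 methoxy, C7 oxygen).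

**Route**

Step 1
Reactants: 1 4-(benzyloxy)-3-methoxybenzaldehyde
Product: 2 4-(benzyloxy)-2-bromo-5-methoxybenzaldehyde
Conditions: Br2, NaOAc, AcOH, rt
Reagents that add atoms: bromine BrBr
Why: Electrophilic aromatic bromination should go to the only unhindered position that is para to a donor (para to OMe, ortho to CHO), as in the bromination of veratraldehyde.

Step 2
Reactants: 2 4-(benzyloxy)-2-bromo-5-methoxybenzaldehyde; 3 4-methoxy-2-methylidene-4-oxobutanoic acid (itaconic acid 4-methyl ester)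
Product: 5 7-(benzyloxy)-6-methoxy-3-(methoxycarbonyl)naphthalene-2-carboxylic acid, via arylidenesuccinic acid 4 (not isolated)
Conditions: Pd(OAc)2 (5 mol%), P(o-tol)3 (10 mol%), NaOAc (4 equiv), DMF, 120 °C; then aq. HCl
Reagents that add atoms: none
Why: Domino Heck reaction and intramolecular aldol condensation: the arylpalladium species adds to the terminal CH2 of the acrylic acid unit, the ester-activated CH2 of 4 condenses with the ortho formyl group and aromatization drives the sequence, so the former C–Br carbon ends next to C1 and the acid-bearing C2, the former formyl carbon becomes C4 next to the ester-bearing C3, and the two carboxyl groups are differentiated from the outset.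

Step 3
Reactants: 5 7-(benzyloxy)-6-methoxy-3-(methoxycarbonyl)naphthalene-2-carboxylic acid; 6 (2R)-2-amino-3,3-dimethylbutan-1-ol
Product: 8 methyl 7-(benzyloxy)-2-{[(2R)-1-hydroxy-3,3-dimethylbutan-2-yl]carbamoyl}-6-methoxynaphthalene-3-carboxylate, via acid chloride 7 (not isolated)
Conditions: (COCl)2, DMF (cat.), CH2Cl2, 0 °C → rt; then 6, Et3N, CH2Cl2, 0 °C
Reagents that add atoms: none
Why: Acid chloride formation followed by N-selective acylation of the amino alcohol (the amine is far more nucleophilic than the hindered hydroxyl); the stereocenter of 6 is not touched.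

Step 4
Reactants: 8 methyl 7-(benzyloxy)-2-{[(2R)-1-hydroxy-3,3-dimethylbutan-2-yl]carbamoyl}-6-methoxynaphthalene-3-carboxylate
Product: 10 methyl 7-(benzyloxy)-2-[(4R)-4-tert-butyl-4,5-dihydro-1,3-oxazol-2-yl]-6-methoxynaphthalene-3-carboxylate, via mesylate 9 (not isolated)
Conditions: MsCl, Et3N, CH2Cl2, 0 °C → rt
Reagents that add atoms: none
Why: Cyclodehydration of a β-hydroxy amide by O-mesylation and 5-exo-tet displacement by the amide oxygen at the CH2 carbon, so the tert-butyl-bearing stereocenter keeps its (R) configuration.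

Step 5
Reactants: 10 methyl 7-(benzyloxy)-2-[(4R)-4-tert-butyl-4,5-dihydro-1,3-oxazol-2-yl]-6-methoxynaphthalene-3-carboxylate
Product: 11 {7-(benzyloxy)-2-[(4R)-4-tert-butyl-4,5-dihydro-1,3-oxazol-2-yl]-6-methoxynaphthalen-3-yl}methanol
Conditions: LiBH4, THF, 0 °C → rt; aq. NaHCO3 work-up
Reagents that add atoms: none
Why: Chemoselective borohydride reduction of the ester, which leaves the oxazoline C=N bond intact; the neutral work-up avoids acid-catalysed lactonization of the ortho-hydroxymethyl oxazoline.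

Step 6
Reactants: 11 {7-(benzyloxy)-2-[(4R)-4-tert-butyl-4,5-dihydro-1,3-oxazol-2-yl]-6-methoxynaphthalen-3-yl}methanol
Product: 12 (4R)-2-[7-(benzyloxy)-3-({[tert-butyl(dimethyl)silyl]oxy}methyl)-6-methoxynaphthalen-2-yl]-4-tert-butyl-4,5-dihydro-1,3-oxazole
Conditions: TBSCl, imidazole, DMF, rt
Reagents that add atoms: tert-butyldimethylsilyl chloride CC(C)(C)[Si](C)(C)Cl
Why: Standard silylation of a primary alcohol; the bulky, weakly Lewis-basic silyl ether should not chelate lithium in step 8 and survives every step up to the last.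

Step 7
Reactants: 13 4-bromo-2,6-dimethoxyphenol
Product: 14 2-(benzyloxy)-5-bromo-1,3-dimethoxybenzene
Conditions: BnBr, K2CO3, DMF, 60 °C
Reagents that add atoms: benzyl bromide BrCc1ccccc1
Why: Williamson ether synthesis on an acidic, moderately hindered phenol.

Step 8
Reactants: 12 (4R)-2-[7-(benzyloxy)-3-({[tert-butyl(dimethyl)silyl]oxy}methyl)-6-methoxynaphthalen-2-yl]-4-tert-butyl-4,5-dihydro-1,3-oxazole; 14 2-(benzyloxy)-5-bromo-1,3-dimethoxybenzene
Product: 18 (4R)-2-[(1R,2S)-7-(benzyloxy)-1-[4-(benzyloxy)-3,5-dimethoxyphenyl]-3-({[tert-butyl(dimethyl)silyl]oxy}methyl)-6-methoxy-1,2-dihydronaphthalen-2-yl]-4-tert-butyl-4,5-dihydro-1,3-oxazole, via aryllithium 15 (not isolated), via lithium aza-enolate 16 (not isolated), via cis-dihydronaphthalene 17 (not isolated)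
Conditions: 14 (1.6 equiv), t-BuLi (3.2 equiv), THF, −78 °C; then 12, THF, −78 → −30 °C; MeOH, −78 °C → rt; then NaOMe (0.3 equiv), MeOH/THF, 40 °C, argon
Reagents that add atoms: none
Why: Bromine–lithium exchange on 14 (two equivalents of t-BuLi, so that no alkyl bromide remains to alkylate the aza-enolate) gives aryllithium 15, which binds to the oxazoline nitrogen of 12 in the conformer with N syn to C1 and transfers its aryl group to C1, the β-carbon of the vinylogous imidate, to give aza-enolate 16 with loss of aromaticity in ring B only. The closest known reaction type is the Meyers dearomatizing conjugate addition of organolithium reagents to chiral 2-naphthyloxazolines. No ring is closed. C1 is set by the auxiliary: the (4R) tert-butyl group shields one face of the nitrogen-bound reagent, so the aryl group should be delivered anti to it, which gives (1R). C2 is set under thermodynamic control: methanol protonates 16 anti to the new aryl group (cis isomer 17), and methoxide then equilibrates C2 through the aza-enolate to the trans isomer 18, the only one in which the C1 aryl group (peri strain with C8–H) and the C2 oxazoline (A(1,2) strain with the C3 substituent) can both be pseudoaxial. The step needs regioselectivity for C1 (C3 is substituted and attack there would break the aromaticity of both rings) and chemoselectivity for addition over deprotonation of the C3 CH2 group, which the low kinetic basicity of the aryllithium at low temperature and the non-chelating silyl ether should secure.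

Step 9
Reactants: 18 (4R)-2-[(1R,2S)-7-(benzyloxy)-1-[4-(benzyloxy)-3,5-dimethoxyphenyl]-3-({[tert-butyl(dimethyl)silyl]oxy}methyl)-6-methoxy-1,2-dihydronaphthalen-2-yl]-4-tert-butyl-4,5-dihydro-1,3-oxazole
Product: 21 (1R,2S)-7-(benzyloxy)-1-[4-(benzyloxy)-3,5-dimethoxyphenyl]-3-({[tert-butyl(dimethyl)silyl]oxy}methyl)-6-methoxy-1,2-dihydronaphthalene-2-carbaldehyde, via oxazolinium triflate 19 (not isolated), via oxazolidine 20 (not isolated)
Conditions: MeOTf, CH2Cl2, 0 °C → rt; NaBH4, THF/MeOH, 0 °C; oxalic acid, THF/H2O, 0 °C → rt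
Reagents that add atoms: water O
Why: Reductive unmasking of an oxazoline to an aldehyde (N-methylation, hydride reduction of the oxazolinium ion to the N,O-acetal, mild acid hydrolysis); C2 is already in its thermodynamic trans configuration, and cold, mild hydrolysis is chosen to keep the double bond at C3=C4.

Step 10
Reactants: 21 (1R,2S)-7-(benzyloxy)-1-[4-(benzyloxy)-3,5-dimethoxyphenyl]-3-({[tert-butyl(dimethyl)silyl]oxy}methyl)-6-methoxy-1,2-dihydronaphthalene-2-carbaldehyde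
Product: 22 [(1R,2S)-7-(benzyloxy)-1-[4-(benzyloxy)-3,5-dimethoxyphenyl]-3-({[tert-butyl(dimethyl)silyl]oxy}methyl)-6-methoxy-1,2-dihydronaphthalen-2-yl]methanol
Conditions: NaBH4, MeOH, 0 °C (crude 21 used at once)
Reagents that add atoms: none
Why: Borohydride reduction of the aldehyde, done at once so that the β,γ-unsaturated aldehyde has no time to isomerize; no stereocenter is affected.

Step 11
Reactants: 22 [(1R,2S)-7-(benzyloxy)-1-[4-(benzyloxy)-3,5-dimethoxyphenyl]-3-({[tert-butyl(dimethyl)silyl]oxy}methyl)-6-methoxy-1,2-dihydronaphthalen-2-yl]methanol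
Product: 23 [(1R,2S,3S)-7-(benzyloxy)-1-[4-(benzyloxy)-3,5-dimethoxyphenyl]-3-({[tert-butyl(dimethyl)silyl]oxy}methyl)-6-methoxy-1,2,3,4-tetrahydronaphthalen-2-yl]methanol
Conditions: [Ir(cod)(PCy3)(py)]PF6 (5 mol%), H2 (1 atm), CH2Cl2, rt
Reagents that add atoms: none
Why: Hydroxyl-directed homogeneous hydrogenation: the pseudoaxial C2 hydroxymethyl group, homoallylic to C3=C4 and on the face opposite to the C1 aryl group, binds the cationic iridium catalyst and H2 is delivered to that face, so the C3 silyloxymethyl group should end trans to C2 and cis to the C1 aryl group, which sets (3S).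

Step 12
Reactants: 23 [(1R,2S,3S)-7-(benzyloxy)-1-[4-(benzyloxy)-3,5-dimethoxyphenyl]-3-({[tert-butyl(dimethyl)silyl]oxy}methyl)-6-methoxy-1,2,3,4-tetrahydronaphthalen-2-yl]methanol
Product: 24 (6S,7S,8R)-8-(4-hydroxy-3,5-dimethoxyphenyl)-6,7-bis(hydroxymethyl)-3-methoxy-5,6,7,8-tetrahydronaphthalen-2-ol
Conditions: H2 (1 atm), Pd/C (10 wt%), MeOH, HCl (cat.), rt
Reagents that add atoms: none
Why: Hydrogenolysis of the two aryl benzyl ethers over palladium with concurrent acid-catalysed methanolysis of the primary silyl ether; no stereocenter is labile under these conditions.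

**Compound list**

1 | 4-(benzyloxy)-3-methoxybenzaldehyde | COc1cc(C=O)ccc1OCc1ccccc1 | starting material
2 | 4-(benzyloxy)-2-bromo-5-methoxybenzaldehyde | COc1cc(C=O)c(Br)cc1OCc1ccccc1 | intermediate
3 | 4-methoxy-2-methylidene-4-oxobutanoic acid (itaconic acid 4-methyl ester) | C=C(CC(=O)OC)C(=O)O | starting material
4 | (2E)-2-{[5-(benzyloxy)-2-formyl-4-methoxyphenyl]methylidene}-4-methoxy-4-oxobutanoic acid | COC(=O)C/C(C(=O)O)=C\c1cc(OCc2ccccc2)c(OC)cc1C=O | intermediate
5 | 7-(benzyloxy)-6-methoxy-3-(methoxycarbonyl)naphthalene-2-carboxylic acid | OC(=O)c1cc2cc(OCc3ccccc3)c(OC)cc2cc1C(=O)OC | intermediate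
6 | (2R)-2-amino-3,3-dimethylbutan-1-ol | CC(C)(C)[C@@H](N)CO | starting material
7 | methyl 7-(benzyloxy)-2-(chlorocarbonyl)-6-methoxynaphthalene-3-carboxylate | COC(=O)c1cc2cc(OC)c(OCc3ccccc3)cc2cc1C(Cl)=O | intermediate
8 | methyl 7-(benzyloxy)-2-{[(2R)-1-hydroxy-3,3-dimethylbutan-2-yl]carbamoyl}-6-methoxynaphthalene-3-carboxylate | COC(=O)c1cc2cc(OC)c(OCc3ccccc3)cc2cc1C(=O)N[C@@H](CO)C(C)(C)C | intermediate
9 | methyl 7-(benzyloxy)-2-{[(2R)-1-(methanesulfonyloxy)-3,3-dimethylbutan-2-yl]carbamoyl}-6-methoxynaphthalene-3-carboxylate | COC(=O)c1cc2cc(OC)c(OCc3ccccc3)cc2cc1C(=O)N[C@@H](COS(C)(=O)=O)C(C)(C)C | intermediate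
10 | methyl 7-(benzyloxy)-2-[(4R)-4-tert-butyl-4,5-dihydro-1,3-oxazol-2-yl]-6-methoxynaphthalene-3-carboxylate | COC(=O)c1cc2cc(OC)c(OCc3ccccc3)cc2cc1C4=N[C@H](C(C)(C)C)CO4 | intermediate
11 | {7-(benzyloxy)-2-[(4R)-4-tert-butyl-4,5-dihydro-1,3-oxazol-2-yl]-6-methoxynaphthalen-3-yl}methanol | OCc1cc2cc(OC)c(OCc3ccccc3)cc2cc1C4=N[C@H](C(C)(C)C)CO4 | intermediate
12 | (4R)-2-[7-(benzyloxy)-3-({[tert-butyl(dimethyl)silyl]oxy}methyl)-6-methoxynaphthalen-2-yl]-4-tert-butyl-4,5-dihydro-1,3-oxazole | CC(C)(C)[Si](C)(C)OCc1cc2cc(OC)c(OCc3ccccc3)cc2cc1C4=N[C@H](C(C)(C)C)CO4 | intermediate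
13 | 4-bromo-2,6-dimethoxyphenol | COc1cc(Br)cc(OC)c1O | starting material
14 | 2-(benzyloxy)-5-bromo-1,3-dimethoxybenzene | COc1cc(Br)cc(OC)c1OCc1ccccc1 | intermediate
15 | [4-(benzyloxy)-3,5-dimethoxyphenyl]lithium | [Li]c1cc(OC)c(OCc2ccccc2)c(OC)c1 | intermediate
16 | (1R)-7-(benzyloxy)-1-[4-(benzyloxy)-3,5-dimethoxyphenyl]-3-({[tert-butyl(dimethyl)silyl]oxy}methyl)-2-[(4R)-4-tert-butyl-3-lithio-1,3-oxazolidin-2-ylidene]-6-methoxy-1,2-dihydronaphthalene (lithium aza-enolate) | COc1cc2c(cc1OCc3ccccc3)[C@@H](c4cc(OC)c(OCc5ccccc5)c(OC)c4)C(=C6N([Li])[C@H](C(C)(C)C)CO6)C(CO[Si](C)(C)C(C)(C)C)=C2 | intermediate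
17 | (4R)-2-[(1R,2R)-7-(benzyloxy)-1-[4-(benzyloxy)-3,5-dimethoxyphenyl]-3-({[tert-butyl(dimethyl)silyl]oxy}methyl)-6-methoxy-1,2-dihydronaphthalen-2-yl]-4-tert-butyl-4,5-dihydro-1,3-oxazole (1,2-cis) | COc1cc2c(cc1OCc3ccccc3)[C@@H](c4cc(OC)c(OCc5ccccc5)c(OC)c4)[C@@H](C6=N[C@H](C(C)(C)C)CO6)C(CO[Si](C)(C)C(C)(C)C)=C2 | intermediate
18 | (4R)-2-[(1R,2S)-7-(benzyloxy)-1-[4-(benzyloxy)-3,5-dimethoxyphenyl]-3-({[tert-butyl(dimethyl)silyl]oxy}methyl)-6-methoxy-1,2-dihydronaphthalen-2-yl]-4-tert-butyl-4,5-dihydro-1,3-oxazole (1,2-trans) | COc1cc2c(cc1OCc3ccccc3)[C@@H](c4cc(OC)c(OCc5ccccc5)c(OC)c4)[C@H](C6=N[C@H](C(C)(C)C)CO6)C(CO[Si](C)(C)C(C)(C)C)=C2 | intermediate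
19 | (4R)-2-[(1R,2S)-7-(benzyloxy)-1-[4-(benzyloxy)-3,5-dimethoxyphenyl]-3-({[tert-butyl(dimethyl)silyl]oxy}methyl)-6-methoxy-1,2-dihydronaphthalen-2-yl]-4-tert-butyl-3-methyl-4,5-dihydro-1,3-oxazol-3-ium trifluoromethanesulfonate | COc1cc2c(cc1OCc3ccccc3)[C@@H](c4cc(OC)c(OCc5ccccc5)c(OC)c4)[C@H](C6=[N+](C)[C@H](C(C)(C)C)CO6)C(CO[Si](C)(C)C(C)(C)C)=C2.[O-]S(=O)(=O)C(F)(F)F | intermediate
20 | (4R)-2-[(1R,2S)-7-(benzyloxy)-1-[4-(benzyloxy)-3,5-dimethoxyphenyl]-3-({[tert-butyl(dimethyl)silyl]oxy}methyl)-6-methoxy-1,2-dihydronaphthalen-2-yl]-4-tert-butyl-3-methyl-1,3-oxazolidine (both epimers at C2 of the oxazolidine) | COc1cc2c(cc1OCc3ccccc3)[C@@H](c4cc(OC)c(OCc5ccccc5)c(OC)c4)[C@H](C6N(C)[C@H](C(C)(C)C)CO6)C(CO[Si](C)(C)C(C)(C)C)=C2 | intermediate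
21 | (1R,2S)-7-(benzyloxy)-1-[4-(benzyloxy)-3,5-dimethoxyphenyl]-3-({[tert-butyl(dimethyl)silyl]oxy}methyl)-6-methoxy-1,2-dihydronaphthalene-2-carbaldehyde | COc1cc2c(cc1OCc3ccccc3)[C@@H](c4cc(OC)c(OCc5ccccc5)c(OC)c4)[C@H](C=O)C(CO[Si](C)(C)C(C)(C)C)=C2 | intermediate
22 | [(1R,2S)-7-(benzyloxy)-1-[4-(benzyloxy)-3,5-dimethoxyphenyl]-3-({[tert-butyl(dimethyl)silyl]oxy}methyl)-6-methoxy-1,2-dihydronaphthalen-2-yl]methanol | COc1cc2c(cc1OCc3ccccc3)[C@@H](c4cc(OC)c(OCc5ccccc5)c(OC)c4)[C@H](CO)C(CO[Si](C)(C)C(C)(C)C)=C2 | intermediate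
23 | [(1R,2S,3S)-7-(benzyloxy)-1-[4-(benzyloxy)-3,5-dimethoxyphenyl]-3-({[tert-butyl(dimethyl)silyl]oxy}methyl)-6-methoxy-1,2,3,4-tetrahydronaphthalen-2-yl]methanol | COc1cc2c(cc1OCc3ccccc3)[C@@H](c4cc(OC)c(OCc5ccccc5)c(OC)c4)[C@H](CO)[C@@H](CO[Si](C)(C)C(C)(C)C)C2 | intermediate
24 | (6S,7S,8R)-8-(4-hydroxy-3,5-dimethoxyphenyl)-6,7-bis(hydroxymethyl)-3-methoxy-5,6,7,8-tetrahydronaphthalen-2-ol | COc1cc2c(cc1O)[C@@H](c1cc(OC)c(O)c(OC)c1)[C@H](CO)[C@@H](CO)C2 | target

**Step count and risks**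

Total steps: 12. Longest linear sequence: 11 steps (steps 1–6 and 8–12; step 7 is a one-step branch).

Three steps most likely to fail:

1. Step 8 (key step). What may go wrong: the aryllithium may deprotonate the C3 benzylic CH2 group (lateral lithiation, possibly followed by silyl migration) instead of adding to C1, so that 12 is consumed without C–C bond formation. The fallback removes the acidic C–H bonds by raising C3 to the acetal oxidation level. It sets out from 11: oxidation with MnO2 in CH2Cl2 should give 7-(benzyloxy)-2-[(4R)-4-tert-butyl-4,5-dihydro-1,3-oxazol-2-yl]-6-methoxynaphthalene-3-carbaldehyde F1, and HC(OMe)3 with PPTS in MeOH its dimethyl acetal F2. Addition of 15 and methoxide equilibration as in step 8 should give the trans-(1R,2S) adduct F3. PPTS in wet acetone should free the conjugated C3 carbaldehyde F4, and a Luche reduction (NaBH4, CeCl3·7H2O, MeOH, −40 °C) should give the allylic alcohol F5. Silylation (TBSCl, imidazole, DMF) brings the material back to the route at 18.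

2. Step 11. What may go wrong: poor facial selectivity, if the directing effect of the C2 hydroxymethyl group is overridden by the bulky silyloxymethyl group on the alkene, or stalling on the trisubstituted styrene. The fallback sets C3 by steric approach control and corrects C2 afterwards. It sets out from 17, obtained by stopping step 8 after the methanol quench at −78 °C without methoxide. Heterogeneous hydrogenation (H2, 1 atm, Pt/C, EtOAc) should add hydrogen to the face opposite to the two cis substituents and give the all-cis (1R,2R,3S) tetralin oxazoline F6. The sequence of step 9 then leads through the oxazolinium triflate F7 and the oxazolidine F8 to the all-cis aldehyde F9. DBU in CH2Cl2 should epimerize C2 to the all-trans (1R,2S,3S) aldehyde F10, with no double bond left that could migrate. NaBH4 in MeOH returns to the route at 23.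

3. Step 9. What may go wrong: migration of the C3=C4 double bond into conjugation with the new aldehyde (or erosion at C2) during the acid hydrolysis, and partial loss of the silyl ether. The fallback never frees the aldehyde. It sets out from 19: hydrolysis with water in THF followed by NaHCO3 should open the oxazolinium ring to the amino ester [(2R)-3,3-dimethyl-2-(methylamino)butyl] (1R,2S)-7-(benzyloxy)-1-[4-(benzyloxy)-3,5-dimethoxyphenyl]-3-({[tert-butyl(dimethyl)silyl]oxy}methyl)-6-methoxy-1,2-dihydronaphthalene-2-carboxylate F11. Reduction with LiAlH4 in THF at −20 °C returns directly to the route at 22.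

**Further compounds**

F1 | step 8 | 7-(benzyloxy)-2-[(4R)-4-tert-butyl-4,5-dihydro-1,3-oxazol-2-yl]-6-methoxynaphthalene-3-carbaldehyde | O=Cc1cc2cc(OC)c(OCc3ccccc3)cc2cc1C4=N[C@H](C(C)(C)C)CO4
F2 | step 8 | (4R)-2-[7-(benzyloxy)-3-(dimethoxymethyl)-6-methoxynaphthalen-2-yl]-4-tert-butyl-4,5-dihydro-1,3-oxazole | COC(OC)c1cc2cc(OC)c(OCc3ccccc3)cc2cc1C4=N[C@H](C(C)(C)C)CO4
F3 | step 8 | (4R)-2-[(1R,2S)-7-(benzyloxy)-1-[4-(benzyloxy)-3,5-dimethoxyphenyl]-3-(dimethoxymethyl)-6-methoxy-1,2-dihydronaphthalen-2-yl]-4-tert-butyl-4,5-dihydro-1,3-oxazole | COc1cc2c(cc1OCc3ccccc3)[C@@H](c4cc(OC)c(OCc5ccccc5)c(OC)c4)[C@H](C6=N[C@H](C(C)(C)C)CO6)C(C(OC)OC)=C2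
F4 | step 8 | (1R,2S)-7-(benzyloxy)-1-[4-(benzyloxy)-3,5-dimethoxyphenyl]-2-[(4R)-4-tert-butyl-4,5-dihydro-1,3-oxazol-2-yl]-6-methoxy-1,2-dihydronaphthalene-3-carbaldehyde | COc1cc2c(cc1OCc3ccccc3)[C@@H](c4cc(OC)c(OCc5ccccc5)c(OC)c4)[C@H](C6=N[C@H](C(C)(C)C)CO6)C(C=O)=C2
F5 | step 8 | {(1R,2S)-7-(benzyloxy)-1-[4-(benzyloxy)-3,5-dimethoxyphenyl]-2-[(4R)-4-tert-butyl-4,5-dihydro-1,3-oxazol-2-yl]-6-methoxy-1,2-dihydronaphthalen-3-yl}methanol | COc1cc2c(cc1OCc3ccccc3)[C@@H](c4cc(OC)c(OCc5ccccc5)c(OC)c4)[C@H](C6=N[C@H](C(C)(C)C)CO6)C(CO)=C2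
F6 | step 11 | (4R)-2-[(1R,2R,3S)-7-(benzyloxy)-1-[4-(benzyloxy)-3,5-dimethoxyphenyl]-3-({[tert-butyl(dimethyl)silyl]oxy}methyl)-6-methoxy-1,2,3,4-tetrahydronaphthalen-2-yl]-4-tert-butyl-4,5-dihydro-1,3-oxazole | COc1cc2c(cc1OCc3ccccc3)[C@@H](c4cc(OC)c(OCc5ccccc5)c(OC)c4)[C@@H](C6=N[C@H](C(C)(C)C)CO6)[C@@H](CO[Si](C)(C)C(C)(C)C)C2
F7 | step 11 | (4R)-2-[(1R,2R,3S)-7-(benzyloxy)-1-[4-(benzyloxy)-3,5-dimethoxyphenyl]-3-({[tert-butyl(dimethyl)silyl]oxy}methyl)-6-methoxy-1,2,3,4-tetrahydronaphthalen-2-yl]-4-tert-butyl-3-methyl-4,5-dihydro-1,3-oxazol-3-ium trifluoromethanesulfonate | COc1cc2c(cc1OCc3ccccc3)[C@@H](c4cc(OC)c(OCc5ccccc5)c(OC)c4)[C@@H](C6=[N+](C)[C@H](C(C)(C)C)CO6)[C@@H](CO[Si](C)(C)C(C)(C)C)C2.[O-]S(=O)(=O)C(F)(F)F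
F8 | step 11 | (4R)-2-[(1R,2R,3S)-7-(benzyloxy)-1-[4-(benzyloxy)-3,5-dimethoxyphenyl]-3-({[tert-butyl(dimethyl)silyl]oxy}methyl)-6-methoxy-1,2,3,4-tetrahydronaphthalen-2-yl]-4-tert-butyl-3-methyl-1,3-oxazolidine | COc1cc2c(cc1OCc3ccccc3)[C@@H](c4cc(OC)c(OCc5ccccc5)c(OC)c4)[C@@H](C6N(C)[C@H](C(C)(C)C)CO6)[C@@H](CO[Si](C)(C)C(C)(C)C)C2
F9 | step 11 | (1R,2R,3S)-7-(benzyloxy)-1-[4-(benzyloxy)-3,5-dimethoxyphenyl]-3-({[tert-butyl(dimethyl)silyl]oxy}methyl)-6-methoxy-1,2,3,4-tetrahydronaphthalene-2-carbaldehyde | COc1cc2c(cc1OCc3ccccc3)[C@@H](c4cc(OC)c(OCc5ccccc5)c(OC)c4)[C@@H](C=O)[C@@H](CO[Si](C)(C)C(C)(C)C)C2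
F10 | step 11 | (1R,2S,3S)-7-(benzyloxy)-1-[4-(benzyloxy)-3,5-dimethoxyphenyl]-3-({[tert-butyl(dimethyl)silyl]oxy}methyl)-6-methoxy-1,2,3,4-tetrahydronaphthalene-2-carbaldehyde | COc1cc2c(cc1OCc3ccccc3)[C@@H](c4cc(OC)c(OCc5ccccc5)c(OC)c4)[C@H](C=O)[C@@H](CO[Si](C)(C)C(C)(C)C)C2
F11 | step 9 | [(2R)-3,3-dimethyl-2-(methylamino)butyl] (1R,2S)-7-(benzyloxy)-1-[4-(benzyloxy)-3,5-dimethoxyphenyl]-3-({[tert-butyl(dimethyl)silyl]oxy}methyl)-6-methoxy-1,2-dihydronaphthalene-2-carboxylate | COc1cc2c(cc1OCc3ccccc3)[C@@H](c4cc(OC)c(OCc5ccccc5)c(OC)c4)[C@H](C(=O)OC[C@H](NC)C(C)(C)C)C(CO[Si](C)(C)C(C)(C)C)=C2
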